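**Retrosynthetic overview**

1. Ring A (spiro δ-lactone) and the tertiary carbinol of ring B are added last to the ring-B ketone of a pentacyclic keto lactone, by vinylation, acetone aldol–lactonisation, methylenation and hydration.
2. The bicyclo[2.2.2]octanone cage with its γ-lactone is traced back to a linear 6-5-5 tricycle: a ring-B/ring-C enone fused to an outer cyclopentane (ring D) that is a 1-isopropenyl-cyclopentane-1,2-diol carrying CO2H and CH2OH.
3. In the key step a Lewis acid closes the isopropenyl CH2 onto the enone β-carbon. The cage carbocycle made of the spiro carbon, CH2, C(CH3), CH(O), CH(CO2) and the CH2O-bearing bridgehead first appears as a seven-membered ring in a bicyclo[3.2.1]octyl cation. It is then contracted to six by a 1,2-shift of the CH(OSi) carbon from the carbinol carbon, which becomes the bridging ketone.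
4. The feature that makes this possible: the tertiary allylic carbinol carbon of ring D and the enone β-carbon sit 1,3-cis across the ring-C/ring-D fusion, and the ring-D bond to the CH(OSi) carbon is axial to the cationic centre.
5. Ring order: ring D (bought, C2-symmetric, the only source of chirality), then ring B attached by alkylation, ring C by aldol condensation, cage plus γ-lactone in the key step, ring A last.

Key step: step 12

Assumption: dimethyl (1R,2R)-4-oxocyclopentane-1,2-dicarboxylate is taken as a purchasable single enantiomer (it derives from the resolved trans-diacid); all other stereocentres are set relative to it.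

**Step 1**
Reactants: 1 3-ethoxy-2-methylcyclohex-2-en-1-one
Product: 2 2-(bromomethyl)-3-ethoxycyclohex-2-en-1-one
Conditions: NBS, AIBN (cat.), PhCF3, 80 °C
Reagents that add atoms: N-bromosuccinimide O=C1CCC(=O)N1Br
Why: Wohl–Ziegler bromination, in which hydrogen abstraction from the methyl group gives an allyl radical conjugated through the enol-ether double bond, so the primary allylic bromide should form in preference to ring bromination; no stereocentre.

**Step 2**
Reactants: 3 dimethyl (1R,2R)-4-oxocyclopentane-1,2-dicarboxylate
Product: 4 dimethyl (1R,2R)-3-methyl-4-oxocyclopentane-1,2-dicarboxylate (both 3-epimers)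
Conditions: LiN(i-Pr)2 (1.05 equiv), THF, −78 °C; MeI, −78 to −20 °C
Reagents that add atoms: iodomethane CI
Why: kinetic enolate alkylation of a C2-symmetric ketone, so both α-CH2 groups are equivalent and one constitution forms; the configuration of the new methine does not matter because step 4 makes it quaternary.

**Step 3**
Reactants: 4 dimethyl (1R,2R)-3-methyl-4-oxocyclopentane-1,2-dicarboxylate
Product: 5 dimethyl 3-methyl-4-(trimethylsilyloxy)cyclopent-3-ene-1,2-dicarboxylate (trans-diester)
Conditions: Me3SiCl, Et3N, DMF, 80 °C
Reagents that add atoms: chlorotrimethylsilane C[Si](C)(C)Cl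
Why: silylation under equilibrating conditions should give the more substituted silyl enol ether, which fixes the regiochemistry of the next alkylation.

**Step 4**
Reactants: 5 silyl enol ether; 2 2-(bromomethyl)-3-ethoxycyclohex-2-en-1-one
Product: 7 dimethyl 3-[(2-ethoxy-6-oxocyclohex-1-enyl)methyl]-3-methyl-4-oxocyclopentane-1,2-dicarboxylate (1,2-trans; 3-methyl cis to the 2-ester), via ammonium enolate 6 (not isolated)
Conditions: BnMe3NF (anhydrous), 4 Å MS, THF, −20 °C to rt
Reagents that add atoms: none
Why: fluoride-induced regiospecific enolate alkylation (tolerated by the esters), in which the allylic bromide attacks the enolate face opposite to the ester on the adjacent carbon; this sets the quaternary centre with methyl cis and the CH2–ring-B arm trans to that ester.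

**Step 5**
Reactants: 7 keto diester
Product: 8 2-(methoxycarbonyl)-3-[(2-ethoxy-6-oxocyclohex-1-enyl)methyl]-3-methyl-4-oxocyclopentane-1-carboxylic acid
Conditions: LiOH·H2O (1.05 equiv), THF/H2O, 0 °C; dilute HCl to pH 3 at 0 °C
Reagents that add atoms: lithium hydroxide [Li+].[OH-]
Why: saponification should differentiate the esters by steric access, since the ester next to the quaternary carbon is neopentyl-like and survives while the other is cleaved; the vinylogous ester is stable to hydroxide and no stereocentre is touched.

**Step 6**
Reactants: 8 keto acid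
Product: 10 5-(tert-butyldimethylsilyloxy) derivative of 8 (silyloxy trans to the 1-carboxyl; cis to the 3-methyl), via bis-silyl enol ether 9 (not isolated)
Conditions: TBSOTf (2.3 equiv), Et3N, CH2Cl2, 0 °C; then mCPBA, NaHCO3, −20 to 0 °C; aq. citric acid
Reagents that add atoms: tert-butyldimethylsilyl trifluoromethanesulfonate CC(C)(C)[Si](C)(C)OS(=O)(=O)C(F)(F)F; 3-chloroperbenzoic acid OOC(=O)c1cccc(Cl)c1
Why: Rubottom oxidation, in which enolisation can only go toward the single α-CH2, the peracid attacks anti to the adjacent carboxyl group and the 1,4-silyl shift leaves the new oxygen as its TBS ether.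

**Step 7**
Reactants: 10 α-silyloxy keto acid
Product: 11 5-(tert-butyldimethylsilyloxy)-3-[(2,6-dioxocyclohexyl)methyl]-2-(methoxycarbonyl)-3-methyl-4-oxocyclopentane-1-carboxylic acid
Conditions: 1 M HCl, THF, 0 °C
Reagents that add atoms: water O
Why: acid hydrolysis of the vinylogous ester frees the 2-substituted cyclohexane-1,3-dione needed for ring C; the secondary silyl ether and the methyl ester should survive cold dilute acid.

**Step 8**
Reactants: 11 trione acid
Product: 12 4-hydroxy-4-isopropenyl derivative of 11 (4-OH cis to the 5-OTBS; isopropenyl cis to the CH2–dione arm)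
Conditions: CH2=C(CH3)MgBr (4.5 equiv), CeCl3 (anhydrous), THF, −78 to −40 °C; aq. NH4Cl
Reagents that add atoms: isopropenylmagnesium bromide CC(=C)[Mg]Br
Why: organocerium 1,2-addition to the only free ketone (acid and dione are masked as magnesium salts by the first two equivalents), with Felkin–Anh attack anti to the α-silyloxy and α-methyl groups placing the isopropenyl group on the face of the CH2–ring-B arm.

**Step 9**
Reactants: 12 isopropenyl carbinol
Product: 13 the 2-formyl analogue of 12 (CO2CH3 replaced by CHO)
Conditions: i-Bu2AlH (5 equiv), CH2Cl2, −78 °C; aq. potassium sodium tartrate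
Reagents that add atoms: none
Why: partial reduction of the only remaining ester, whose neopentyl tetrahedral aluminate is stable at −78 °C, while the aluminium carboxylate and aluminium dionate are not reduced; no stereocentre changes.

**Step 10**
Reactants: 13 aldehyde
Product: 15 tricyclic enone aldehyde (ring-B cyclohexenone fused through its tetrasubstituted C=C to cyclopentene ring C; ring C cis-fused to ring D; CHO on the new quaternary carbon cis to the ring methyl), via aldol 14 (not isolated)
Conditions: pyrrolidine (20 mol %), AcOH (20 mol %), DMSO, 40 °C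
Reagents that add atoms: none
Why: Hajos–Parrish-type enamine aldol condensation (5-exo attack of the aldehyde α-carbon on one of the two equivalent dione carbonyls, then dehydration); only the aldehyde forms an enamine and the tether allows only cis fusion, which sets the quaternary carbon.

**Step 11**
Reactants: 15 enone aldehyde
Product: 16 tricyclic enone alcohol (CHO reduced to CH2OH; CH2OH trans to CO2H on ring D)
Conditions: NaBH4, MeOH/CH2Cl2, −78 °C
Reagents that add atoms: none
Why: chemoselective borohydride reduction of an aldehyde in the presence of a tetrasubstituted enone at low temperature; the trans hydroxy acid cannot lactonise at this stage.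

**Step 12**
Reactants: 16 tricyclic enone alcohol
Product: 19 pentacyclic keto lactone (bicyclo[2.2.2]octanone cage with OTBS; γ-lactone; ring C; cis-fused ring-B ketone), via bicyclo[3.2.1]octyl cation 17 (not isolated), via hydroxy acid 18 (not isolated)
Conditions: EtAlCl2 (5 equiv), CH2Cl2, −78 to 0 °C; then 1 M HCl, THF, rt
Reagents that add atoms: none
Why: Proposed new method: EtAlCl2 first converts the three OH groups into aluminium alkoxides and carboxylate (so the tertiary allylic carbinol cannot ionise) and then activates the ring-B enone, whose β-carbon is attacked by the CH2 terminus of the isopropenyl group held over it on the concave face (6-endo-trig closure; the closest known types are the Lewis-acid enone–olefin cyclisation and the pinacol-terminated Prins cyclisation), giving cation 17 in which the future cage ring is still seven-membered. In 17 the bond from the carbinol carbon to the CH(OTBS) carbon is axial and parallel to the vacant orbital while the bond to the quaternary ring-fusion carbon lies near its nodal plane, so the CH(OTBS) carbon migrates suprafacially with retention: the seven-membered ring contracts to the six-membered cage ring, ring D expands to the cyclohexanone and the carbinol becomes the bridging ketone. The spiro quaternary carbon is set by the tether (only the concave face is in reach), the methyl-bearing bridgehead by the suprafacial shift, the silyloxy carbon keeps its configuration and ends syn to the ketone bridge, and the ring-B α-carbon equilibrates to the cis-fused ketone in the acidic work-up. After the shift the CH2OH and CO2H groups, trans on ring D, are gauche on the cage and close the γ-lactone by 5-exo-trig acyl substitution in 1 M HCl. The selectivities needed are enone activation rather than ionisation of the allylic alcohol (secured by the aluminium alkoxide) and migration of the CH(OTBS) carbon rather than the ring-fusion carbon (secured by the axial alignment).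

**Step 13**
Reactants: 19 pentacyclic keto lactone
Product: 20 (E)-enoate (19 carrying CH=CH–CO2CH3 on the ring-B CH2 next to the ketone; epimers at that carbon)
Conditions: LiN(SiMe3)2 (2.1 equiv), THF, −78 °C; methyl (E)-3-(phenylsulfonyl)prop-2-enoate, −78 to −40 °C; AcOH
Reagents that add atoms: methyl (E)-3-(phenylsulfonyl)prop-2-enoate COC(=O)/C=C/S(=O)(=O)c1ccccc1
Why: the kinetic enolate at the only accessible α-CH2 of the ring-B ketone (the other α-carbon is the hindered ring-fusion methine; the cage ketone has no α-hydrogen) undergoes conjugate addition–elimination; the new methine is epimerisable and becomes quaternary in step 14.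

**Step 14**
Reactants: 20 (E)-enoate
Product: 21 spiro lactone ketone (ring A complete; ring-B ketone still present)
Conditions: LiN(SiMe3)2 (1.1 equiv), THF, −78 °C; acetone, CeCl3, −78 to 0 °C; aq. NH4Cl
Reagents that add atoms: acetone CC(C)=O
Why: aldol addition of the extended enolate to acetone at the carbon α to the ketone, from the face opposite to the pseudo-axial CH2 bond of ring C, followed by lactonisation onto the (Z)-enoate; the dienolate should interconvert E and Z forms, only the (Z)-aldolate can cyclise, and loss of methoxide makes the aldol irreversible and sets the spiro centre.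

**Step 15**
Reactants: 21 spiro lactone ketone
Product: 22 methylene compound (ring-B C=O replaced by C=CH2)
Conditions: Zn, CH2Br2, TiCl4, THF/CH2Cl2, 0 °C to rt
Reagents that add atoms: dibromomethane BrCBr
Why: Takai–Lombardo methylenation, which suits hindered and easily enolised ketones and leaves lactones alone; the cage ketone between two quaternary carbons should not react.

**Step 16**
Reactants: 22 methylene compound
Product: 23 tert-butyldimethylsilyl ether of the target
Conditions: Co(acac)2 (20 mol %), PhSiH3, O2 (1 atm), THF/i-PrOH, rt; then PPh3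
Reagents that add atoms: dioxygen O=O
Why: Mukaiyama hydration (hydrogen-atom transfer to the CH2 terminus, O2 capture of the tertiary radical, reduction of the peroxide), in which oxygen should enter opposite to the gem-dimethyl-bearing carbon of ring A and so give the tertiary alcohol with methyl cis to that carbon; the electron-poor lactone alkene should react much more slowly.

**Step 17**
Reactants: 23 silyl ether
Product: 24 target CNP0360620.3
Conditions: HF·pyridine, THF, 0 °C to rt
Reagents that add atoms: none
Why: fluoride cleavage of the secondary silyl ether under weakly acidic conditions, which avoid retro-aldol opening of the β-hydroxy ketone.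

**Compound list**

1 | 3-ethoxy-2-methylcyclohex-2-en-1-one | CCOC1=C(C)C(=O)CCC1 | starting material
2 | 2-(bromomethyl)-3-ethoxycyclohex-2-en-1-one | CCOC1=C(CBr)C(=O)CCC1 | intermediate
3 | dimethyl (1R,2R)-4-oxocyclopentane-1,2-dicarboxylate | COC(=O)[C@@H]1CC(=O)C[C@H]1C(=O)OC | starting material
4 | dimethyl (1R,2R)-3-methyl-4-oxocyclopentane-1,2-dicarboxylate (3-epimers) | COC(=O)[C@@H]1C(C)C(=O)C[C@H]1C(=O)OC | intermediate
5 | dimethyl 3-methyl-4-(trimethylsilyloxy)cyclopent-3-ene-1,2-dicarboxylate (trans) | COC(=O)[C@@H]1C(C)=C(O[Si](C)(C)C)C[C@H]1C(=O)OC | intermediate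
6 | benzyltrimethylammonium enolate of 4 | COC(=O)[C@@H]1C(C)=C([O-])C[C@H]1C(=O)OC.C[N+](C)(C)Cc1ccccc1 | intermediate (not isolated)
7 | dimethyl 3-[(2-ethoxy-6-oxocyclohex-1-enyl)methyl]-3-methyl-4-oxocyclopentane-1,2-dicarboxylate | CCOC1=C(C[C@@]2(C)C(=O)C[C@@H](C(=O)OC)[C@@H]2C(=O)OC)C(=O)CCC1 | intermediate
8 | 1-carboxylic acid of 7 (2-methyl ester kept) | CCOC1=C(C[C@@]2(C)C(=O)C[C@@H](C(=O)O)[C@@H]2C(=O)OC)C(=O)CCC1 | intermediate
9 | TBS ester and TBS enol ether of 8 | CCOC1=C(C[C@@]2(C)C(O[Si](C)(C)C(C)(C)C)=C[C@@H](C(=O)O[Si](C)(C)C(C)(C)C)[C@@H]2C(=O)OC)C(=O)CCC1 | intermediate (not isolated)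
10 | 5-(tert-butyldimethylsilyloxy) keto acid | CCOC1=C(C[C@@]2(C)C(=O)[C@H](O[Si](C)(C)C(C)(C)C)[C@@H](C(=O)O)[C@@H]2C(=O)OC)C(=O)CCC1 | intermediate
11 | trione acid (2-substituted cyclohexane-1,3-dione) | O=C1CCCC(=O)C1C[C@@]2(C)C(=O)[C@H](O[Si](C)(C)C(C)(C)C)[C@@H](C(=O)O)[C@@H]2C(=O)OC | intermediate
12 | isopropenyl carbinol | O=C1CCCC(=O)C1C[C@@]2(C)[C@@](O)(C(C)=C)[C@H](O[Si](C)(C)C(C)(C)C)[C@@H](C(=O)O)[C@@H]2C(=O)OC | intermediate
13 | aldehyde | O=C1CCCC(=O)C1C[C@@]2(C)[C@@](O)(C(C)=C)[C@H](O[Si](C)(C)C(C)(C)C)[C@@H](C(=O)O)[C@@H]2C=O | intermediate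
14 | aldol (β-hydroxy ketone; two new centres unassigned) | O=C[C@@]12[C@H](C(=O)O)[C@@H](O[Si](C)(C)C(C)(C)C)[C@](O)(C(C)=C)[C@]1(C)CC1C(=O)CCCC21O | intermediate (not isolated)
15 | tricyclic enone aldehyde | O=C[C@@]12[C@H](C(=O)O)[C@@H](O[Si](C)(C)C(C)(C)C)[C@](O)(C(C)=C)[C@]1(C)CC1=C2CCCC1=O | intermediate
16 | tricyclic enone alcohol | OC[C@@]12[C@H](C(=O)O)[C@@H](O[Si](C)(C)C(C)(C)C)[C@](O)(C(C)=C)[C@]1(C)CC1=C2CCCC1=O | intermediate
17 | bicyclo[3.2.1]octyl cation (drawn metal-free, ring-B enol) | OC[C@@]12[C@H](C(=O)O)[C@@H](O[Si](C)(C)C(C)(C)C)[C@]3(O)[C+](C)C[C@]24CCCC(O)=C4C[C@]13C | intermediate (not isolated)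
18 | cage hydroxy acid | O=C1CCC[C@]23C[C@]4(C)C(=O)[C@](C)(C[C@@H]12)[C@@]3(CO)[C@H](C(=O)O)[C@H]4O[Si](C)(C)C(C)(C)C | intermediate (not isolated)
19 | pentacyclic keto lactone | O=C1CCC[C@]23C[C@]4(C)C(=O)[C@](C)(C[C@@H]12)[C@]31COC(=O)[C@@H]1[C@H]4O[Si](C)(C)C(C)(C)C | intermediate
20 | (E)-enoate (epimers at the new methine) | COC(=O)/C=C/C1CC[C@]23C[C@]4(C)C(=O)[C@](C)(C[C@H]2C1=O)[C@]31COC(=O)[C@@H]1[C@H]4O[Si](C)(C)C(C)(C)C | intermediate
21 | spiro lactone ketone | CC1(C)OC(=O)C=C[C@]12CC[C@]13C[C@]4(C)C(=O)[C@](C)(C[C@H]1C2=O)[C@]31COC(=O)[C@@H]1[C@H]4O[Si](C)(C)C(C)(C)C | intermediate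
22 | methylene compound | CC1(C)OC(=O)C=C[C@]12CC[C@]13C[C@]4(C)C(=O)[C@](C)(C[C@H]1C2=C)[C@]31COC(=O)[C@@H]1[C@H]4O[Si](C)(C)C(C)(C)C | intermediate
23 | tert-butyldimethylsilyl ether of the target | CC1(C)OC(=O)C=C[C@]12CC[C@]13C[C@]4(C)C(=O)[C@](C)(C[C@H]1[C@@]2(C)O)[C@]31COC(=O)[C@@H]1[C@H]4O[Si](C)(C)C(C)(C)C | intermediate
24 | CNP0360620.3 | CC1(C)OC(=O)C=C[C@]12CC[C@]13C[C@]4(C)C(=O)[C@](C)(C[C@H]1[C@@]2(C)O)[C@]31COC(=O)[C@@H]1[C@H]4O | target

**Step count and risk**

Total step count: 17. Longest linear sequence: 16 steps (steps 2 to 17 from 3); step 1 is a one-step side branch.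

Steps most likely to fail:

Step 12 (proposed new method). The tertiary allylic alcohol may ionise before the enone is engaged, the cation may be trapped by the carboxylate or lose a proton, or the ring-fusion carbon may migrate instead of the CH(OTBS) carbon. The fallback separates C–C bond formation from the ring contraction and uses only known reaction types. It sets out from 11: the organocerium reagent made from 2-bromo-3-(trimethylsilyl)propene, t-BuLi and CeCl3 is added in place of the isopropenyl reagent to give the 2-(trimethylsilylmethyl)allyl carbinol F1. As in steps 9 to 11, i-Bu2AlH then gives the aldehyde F2, pyrrolidinium acetate the tricyclic enone aldehyde F3 and NaBH4 the enone alcohol F4. An intramolecular Hosomi–Sakurai reaction (TiCl4, CH2Cl2, −78 °C) closes the same bond and stops at the isolable bridged 2-methylene-bicyclo[3.2.1]octan-1-ol F5, which already holds the seven-membered ring. Protonation of its exocyclic methylene (TsOH, CH2Cl2, rt) then triggers the known acid-promoted semipinacol ring contraction of an allylic alcohol, with lactonisation, and the route is rejoined at 19.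

Step 14. The aldol at a congested centre is reversible and is only trapped if the enoate reaches the (Z) geometry; the facial selectivity at the new spiro centre may also be poor. The fallback builds the same ring stepwise from 20. Soft-enolisation C-acetylation (MgBr2·OEt2, i-Pr2NEt, N-acetylbenzotriazole) gives the 2-acetyl ketone F6. MeMgBr with CeCl3 at −78 °C adds only to the less hindered methyl ketone to give the tertiary alcohol F7. Irradiation (350 nm, benzophenone) isomerises the (E)-enoate, and the (Z)-hydroxy ester lactonises to 21, where the route is rejoined.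

Step 16. Oxygen may be captured on the wrong face of the tertiary radical, or hydrogen-atom transfer may reduce the conjugated lactone. The fallback reverses the stereochemical sense of the addition: it sets out from 21, skips step 15 and adds the methyl group as a nucleophile (MeMgBr, CeCl3, THF, −78 °C) to the ring-B ketone. The methyl group should enter on the face the radical route would have oxygenated, and the route is rejoined at 23 (no new compound, entry F0).

**Further compounds**

F1 | step 12 | 2-(trimethylsilylmethyl)allyl carbinol (analogue of 12) | O=C1CCCC(=O)C1C[C@@]2(C)[C@@](O)(C(C[Si](C)(C)C)=C)[C@H](O[Si](C)(C)C(C)(C)C)[C@@H](C(=O)O)[C@@H]2C(=O)OC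
F2 | step 12 | aldehyde (analogue of 13) | O=C1CCCC(=O)C1C[C@@]2(C)[C@@](O)(C(C[Si](C)(C)C)=C)[C@H](O[Si](C)(C)C(C)(C)C)[C@@H](C(=O)O)[C@@H]2C=O
F3 | step 12 | tricyclic enone aldehyde (analogue of 15) | O=C[C@@]12[C@H](C(=O)O)[C@@H](O[Si](C)(C)C(C)(C)C)[C@](O)(C(C[Si](C)(C)C)=C)[C@]1(C)CC1=C2CCCC1=O
F4 | step 12 | tricyclic enone alcohol (analogue of 16) | OC[C@@]12[C@H](C(=O)O)[C@@H](O[Si](C)(C)C(C)(C)C)[C@](O)(C(C[Si](C)(C)C)=C)[C@]1(C)CC1=C2CCCC1=O
F5 | step 12 | bridged 2-methylene-bicyclo[3.2.1]octan-1-ol hydroxy acid | OC[C@@]12[C@H](C(=O)O)[C@@H](O[Si](C)(C)C(C)(C)C)[C@]3(O)C(=C)C[C@]24CCCC(=O)[C@@H]4C[C@]13C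
F6 | step 14 | 2-acetyl ketone bearing the (E)-enoate | COC(=O)/C=C/[C@@]1(C(C)=O)CC[C@]23C[C@]4(C)C(=O)[C@](C)(C[C@H]2C1=O)[C@]31COC(=O)[C@@H]1[C@H]4O[Si](C)(C)C(C)(C)C
F7 | step 14 | tertiary alcohol bearing the (E)-enoate | COC(=O)/C=C/[C@@]1(C(C)(C)O)CC[C@]23C[C@]4(C)C(=O)[C@](C)(C[C@H]2C1=O)[C@]31COC(=O)[C@@H]1[C@H]4O[Si](C)(C)C(C)(C)C
F0 | step 16 | none | none
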